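The numbers in the tables were generated by integration on assumed constants, noise included.

The pitfall I watched for was to read the third reagent, charged at 0.0550 M against 0.050 M of substrate, as a comfortable excess. It can act twice on one molecule: on intermediate B to give target, then on target to give over-reaction product.

common to all: substrate 0.050 M
- epsilon: partner 0.030 M; second reagent 0.060 M; third reagent 0.055 M; capture agent 5 mM; temperature 35 °C; run made earlier
- delta: partner 0.12 M; second reagent 0.060 M; third reagent 0.055 M; capture agent 5 mM; temperature 85 °C; run made earlier
- violet: partner 0.0600 M; second reagent 0.0600 M; third reagent 0.0550 M; capture agent 5.00 mM; temperature 40 °C; time 40 h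
- teal: partner 0.0600 M; second reagent 0.0600 M; third reagent 0.0550 M; capture agent 5.00 mM; temperature 130 °C; time 40 h
- ochre: partner 0.0600 M; second reagent 0.0600 M; third reagent 0.0550 M; capture agent 5.00 mM; temperature 70 °C; time 40 h
- red: partner 0.0600 M; second reagent 0.0600 M; third reagent 0.0550 M; capture agent 5.00 mM; temperature 100 °C; time 40 h

- the flask with the highest amount of target, in percent of the substrate charged ("all alike" if they lie within 1.5 percentage points) (violet / teal / ochre / red / all alike)
- final target, as a percentage of the substrate charged, in violet
- final target, as a percentage of the substrate charged, in teal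
- final target, as a percentage of the substrate charged, in ochre
- final target, as a percentage of the substrate charged, in red

| run | time / h | target / % | substrate / % |
|---|---|---|---|
| epsilon | 8.00 | 0 | 86.5 |
| epsilon | 15.0 | 0.3 | 78.3 |
| epsilon | 25.0 | 0 | 67.8 |
| epsilon | 30.0 | 0.3 | 66.0 |
| epsilon | 40.0 | 0 | 60.8 |
| epsilon | 50.0 | 0 | 56.3 |
| delta | 0.417 | 0.4 | 6.1 |
| delta | 0.667 | 0.5 | 0.8 |
| delta | 1.00 | 1.7 | 0 |
| delta | 2.00 | 4.0 | 0.5 |
| delta | 3.00 | 3.8 | 0.1 |
| delta | 5.00 | 5.4 | 0 |

(standard deviation of a reading: 0.5 percentage points)

- reactions considered so far: third reagent + intermediate B -> target; third reagent + target -> over-reaction product; substrate + partner -> intermediate A; intermediate B + capture agent -> trapped intermediate; second reagent + intermediate A -> intermediate B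

Substrate and partner give intermediate A, second reagent turns that into intermediate B, and capture agent competes for intermediate B. The flasks differ in temperature, so I turned to the readings. In the delta run substrate stood at 0% after 1.00 h, with target at 1.7%, so target comes from a later stage.

I then supposed the capture complete, each capture agent holding one intermediate B, and reckoned with what that supposition leaves free, c(substrate) − c(capture agent). In a flask where the third reagent is the limiting reagent and is used up, a molecule reaching target has taken one third reagent, a molecule of over-reaction product two, and a stranded intermediate none. Twice the free substrate less the third reagent charged is 70.0% of the substrate. This is my spent-reagent ceiling, and in such a flask, with the capture complete, target equals it less twice the stranded intermediates. The readings did not give me the stranded part, so I committed to the ceiling and no further.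

The forecast chose teal, with 0.2% in violet, 71% in teal, 13% in ochre and 66% in red, and reasoned that “Stoichiometry bounds the over-reaction”. Its teal figure stands above my ceiling.

The simulation gave teal as the highest, with 0.489% in violet, 17.0% in teal, 4.72% in ochre and 11.3% in red.

    third reagent + intermediate B → target (k = 0.460 L mol⁻¹ h⁻¹, Ea = 67.0 kJ mol⁻¹)
    third reagent + target → over-reaction product (k = 1.10 L mol⁻¹ h⁻¹, Ea = 54.0 kJ mol⁻¹)
    substrate + partner → intermediate A (k = 1.20 L mol⁻¹ h⁻¹, Ea = 86.0 kJ mol⁻¹)
    intermediate B + capture agent → trapped intermediate (k = 5.30 L mol⁻¹ h⁻¹, Ea = 55.0 kJ mol⁻¹)
    second reagent + intermediate A → intermediate B (k = 0.0290 L mol⁻¹ h⁻¹, Ea = 84.0 kJ mol⁻¹)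
    (constants at 40 °C)

At 40 h teal held 0% third reagent, 0% capture agent, 0% intermediate A and 26.5% intermediate B, and the ceiling less twice that intermediate B is 17.0%, beside the 17.0% found. Red held 0% third reagent and 0% capture agent, with 27.0% intermediate B and 2.35% intermediate A, and the same subtraction gives 11.3%, beside 11.3%. Teal had come to rest: the slowest mode of that flask has a half-life of 1.78 h. Left ten times as long, teal shows target at 17.0% and intermediate B at 26.5%.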